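**Remarks on the chemistry**

- Assumption: the target has no stereocentre and is treated as achiral. Atom labels used throughout: ring A has OH on C1, the ether oxygen on C3 and the chain on C5; ring B has the ether oxygen on C1, OH on C2 and C6 and the chain on C4; the chain runs from C1 (on ring A) to C12 (on ring B).
- Structure check: the ring-opening precursor (C27H37BrO5) and the macrocyclic ketone (C27H36O5) differ by exactly HBr, and the new ring has 20 members (3 ring A atoms, O, 4 ring B atoms, 12 chain carbons). No structure needed redrawing. One count needs care: after ring opening the radical carbon is the eleventh carbon from the carbonyl, with ten methylenes between them.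
- Design changes within the same disconnection:
  - An iridium photocatalyst of the Ir[dF(CF3)ppy]2(dtbbpy)PF6 type (excited state about +1.2 V vs SCE) is judged too weak an oxidant to turn a meta-dioxygenated arene into the radical cation that this type of O–H activation needs. A strongly oxidising acridinium is used instead.
  - The boron partner for the ether coupling is made as the free boronic acid, because pinacol boronates transfer poorly to copper.
  - Nickel loading is raised and the substrate is added slowly, so that the ring B bromide is already on nickel when the chain radical appears.

## Structural features

Target 13 (C24H32O4) is a 20-membered macrocycle in which two benzene rings are joined twice: by a diaryl ether oxygen and by an unbranched, saturated twelve-carbon chain. Ring A is 1,3,5-trisubstituted (OH on C1, ether oxygen on C3, chain C1 on C5). Ring B carries the ether oxygen on C1, hydroxyls on C2 and C6, and chain C12 on C4, para to the ether oxygen. There is no stereocentre, so no stereocentres adjoin and nothing has to be controlled in space. The fragile groups are the three free phenols: ring B is a pyrogallol-type, easily oxidised unit and ring A is a resorcinol-type ring open to electrophiles, so all three are carried as methyl ethers until the last step. The real difficulty is twofold: closing an unbiased 20-membered ring, and forming a diaryl ether whose ring B oxygen is flanked by two ortho oxygen substituents while ring A offers only meta relationships. The key step exploits the fact that chain carbons C1 to C12 are the twelve carbons of a cyclododecane ring. Chain C1 can be the carbinol carbon of a 1-arylcyclododecanol on ring A C5, and chain C12 its ring neighbour, so that breaking the C1–C12 ring bond and joining C12 to ring B C4 turns the 12-ring into the 20-ring.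

## Logic of the disconnections

13 to 12: the three O–CH3 bonds are added back. The free phenols would not survive organolithium, copper-mediated or photo-oxidative steps, and the methyl groups come with the commercial materials, so no protection step is spent. The forward step must cleave three alkyl–oxygen bonds and leave the aryl–oxygen–aryl link alone.

12 to 11: a carbonyl is placed on chain C1, next to ring A. This adds no simplicity by itself, but the aryl ketone is the footprint of an alkoxy-radical ring opening and so unlocks the next cut. The forward step must take an aryl ketone without a para donor all the way to CH2 without touching the aryl ethers.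

11 to 8: the ring B C4–chain C12 bond is cut and chain C12 is joined back to chain C1, turning the ketone into a tertiary alcohol. The 20-membered ring collapses to a 12-membered carbocycle plus an aryl bromide, and the whole chain arrives preassembled with no chain-building steps. The forward step must generate an alkoxy radical in the presence of two electron-rich arenes and deliver the freed primary radical to ring B C4 of the same molecule.

8 to 6 and 7: the ring A C3–O bond of the diaryl ether is cut. This is the convergent point and keeps the oxygen on the ring B piece, which is commercial with its bromide in place. The forward coupling must leave that bromide and the tertiary alcohol untouched, which rules out low-valent metal etherification and points to an oxidative copper coupling at room temperature.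

6 to 4: the C–B bond is exchanged for C–Br. This costs one step and gives a coupling partner orthogonal to the bromide of 7. The forward step must tolerate the free tertiary alcohol.

4 to 1 and 2: the bond between ring A C5 and the carbinol carbon is cut, giving an aryl anion and a ketone. Both pieces are commercial, and 1 is desymmetrised by a single halogen–metal exchange. The forward step must stop at mono-exchange and add to the carbonyl faster than it enolises it.

## Other disconnections considered

Alternative 1: The cut is through ring A itself, at C1–C2 and C3–C4, leading back to cyclobutenone A1, in which a twelve-carbon chain links the four-membered ring to a ring B unit bearing an ethynyl ether.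
- Forward step: heating A1 would open the cyclobutenone to a ketene, which adds across the ynol ether; a second ring opening and a six-electron closure would then give phenol A2, forming ring A and the 20-membered ring together.
- In its favour: ring A is born with its hydroxyl free and the 1,3,5 pattern is fixed by the mechanism. The chain is already saturated, so only one demethylation separates A2 from 13. On endgame length this plan is better than the chosen one by one step.
- Against it: A1 needs a long linear build (chain installation on ring B, a cyclobutenone from a terminal alkyne, and an aryl ethynyl ether that is sensitive to hydration and less nucleophilic than alkoxy- or siloxyacetylenes). The ketene must find the alkyne across a 20-membered ring at elevated temperature, while ketene dimerisation and trapping compete.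
- Comparison: both plans rest on a macrocyclisation without direct precedent, so they are equal on that risk. The chosen plan reaches its precursor 8 in three steps from commercial materials, against an estimated nine or more for A1, and is the better on step economy.

Alternative 2: The cut removes chain C9 as a one-carbon linchpin, breaking C8–C9 and C9–C10 and leading back to dibromide A3 and tosylmethyl isocyanide A4.
- Forward step: double alkylation of A4 by A3 under basic conditions at high dilution would give the macrocyclic alpha-tosyl isocyanide A5, racemic at the quaternary carbon.
- In its favour: this is established ionic chemistry, used for cyclophanes and large-ring ketones, and the linchpin can be placed anywhere along the chain. On precedent and on freedom of design it is better than the chosen plan.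
- Against it: A3 needs two different bromoalkyl arms installed separately on the two rings of a preformed diaryl ether. The ring closure is the second of two alkylations, so oligomers and two-to-two macrocycles compete. Dissolving-metal removal of the tosyl and isocyanide groups would endanger the diaryl ether, so hydrolysis and a separate deoxygenation are needed before reaching 12.
- Comparison: the mechanism is more predictable than a radical–nickel relay, and the stereocentre of A5 is irrelevant because it is erased. The route is estimated at roughly twice the length of the chosen plan, and it too needs a carbonyl removal at the end, so it gains nothing there.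

Alternative 3: The cut is at chain C1=C2 as an alkene, leading back to the 21-membered benzylic sulfone A6, with the sulfur between ring A's benzylic carbon and the remaining eleven chain carbons.
- Forward step: base and a halogen source would halogenate alpha to the sulfone; 1,3-elimination to an episulfone and loss of SO2 would give macrocyclic styrene A7 as a mixture of alkene geometries, and hydrogenation would then give 12.
- In its favour: the macrocyclisation is delegated to thiolate alkylation at high dilution, one of the most dependable large-ring closures, and the ring contraction is well established for cyclophanes. On reliability of ring formation it is better than the chosen plan. The alkene geometry is of no consequence, and the two steps from A7 to 13 equal the chosen plan's two steps from 11.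
- Against it: A6 requires a benzylic electrophile on ring A and an eleven-carbon thiol chain on ring B, then oxidation. The halogenating conditions of the contraction meet two electron-rich arenes. The count from commercial materials is estimated at eleven or more.
- Comparison: structurally it adds and then deletes a sulfur atom, where the chosen plan uses every carbon of a commercial ring. Mechanistically it is the safer choice; on step economy the chosen plan is clearly shorter.

Key step: step 4

## Route

Step 1
Reactants: 1 3,5-dibromoanisole; 2 cyclododecanone
Product: 4 1-(3-bromo-5-methoxyphenyl)cyclododecan-1-ol, via 3-bromo-5-methoxyphenyllithium 3 (not isolated)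
Conditions: n-BuLi (1.0 equiv), Et2O, −78 °C, 30 min; then 2, −78 → 0 °C; aq NH4Cl
Reagents that add atoms: none
Why: Bromine–lithium exchange on one of the two equivalent bromides is fast at −78 °C and the anionic ring resists a second exchange; aryllithium 3 then adds to the carbonyl of 2 (1,2-addition of an organolithium to a ketone), which for a weakly basic aryllithium should outrun enolisation. No stereocentre arises because the carbinol carbon lies on a symmetrical ring.

Step 2
Reactants: 4 1-(3-bromo-5-methoxyphenyl)cyclododecan-1-ol
Product: 6 [3-(1-hydroxycyclododecyl)-5-methoxyphenyl]boronic acid, via dilithio alkoxide 5 (not isolated)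
Conditions: n-BuLi (2.1 equiv), THF, −78 °C; B(OiPr)3 (3 equiv), −78 °C → rt; aq NH4Cl
Reagents that add atoms: triisopropyl borate, CC(C)OB(OC(C)C)OC(C)C; water, O
Why: The first equivalent of base removes the hydroxyl proton and the second performs bromine–lithium exchange to give 5, which is trapped by the borate ester (electrophilic borylation of an aryllithium); mild hydrolysis should release the boronic acid without ionising the tertiary benzylic alcohol. The free acid is preferred to a pinacol ester because it transfers its aryl group to copper far more readily in step 3.

Step 3
Reactants: 6 [3-(1-hydroxycyclododecyl)-5-methoxyphenyl]boronic acid; 7 4-bromo-2,6-dimethoxyphenol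
Product: 8 1-[3-(4-bromo-2,6-dimethoxyphenoxy)-5-methoxyphenyl]cyclododecan-1-ol
Conditions: Cu(OAc)2 (2 equiv), pyridine (5 equiv), 4 Å MS, CH2Cl2, dry air, rt, 48 h
Reagents that add atoms: none
Why: Chan–Lam oxidative C–O coupling: the phenoxide of 7 binds divalent copper, the aryl group of 6 is transferred from boron, and after oxidation to trivalent copper the C–O bond forms by reductive elimination at room temperature. No low-valent metal is present, so the bromide of 7 should stay inert; doubly ortho-substituted halophenols are established partners, and the hindered tertiary alcohol should not compete.

Step 4
Reactants: 8 1-[3-(4-bromo-2,6-dimethoxyphenoxy)-5-methoxyphenyl]cyclododecan-1-ol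
Product: 11 macrocyclic aryl ketone of the tri-O-methyl series (20-membered ring, C=O on chain C1 at ring A C5), via alkoxy radical 9 (not isolated), via ring-opened primary alkyl radical 10 (not isolated)
Conditions: 9-mesityl-3,6-di-tert-butyl-10-phenylacridinium tetrafluoroborate (5 mol%), NiBr2(dme) (20 mol%), 4,4'-di-tert-butyl-2,2'-bipyridine (24 mol%), 2,4,6-collidine (2 equiv), degassed MeCN/PhCF3 (1:1), 8 added by syringe pump over 12 h to 2 mM, 450 nm LEDs, 25 °C, Ar
Reagents that add atoms: none
Why: Proposed new method: the excited acridinium (near +2 V vs SCE) should oxidise one of the electron-rich arenes of 8 (estimated near +1.5 V) to its radical cation, and collidine then takes the hydroxyl proton as the O–H electron passes to the arene hole, so that proton-coupled electron transfer gives alkoxy radical 9. Beta-scission of the ring bond between the carbinol carbon (chain C1) and chain C12, driven by formation of the conjugated aryl ketone and release of transannular strain, gives primary radical 10, whose radical carbon is the eleventh carbon from the carbonyl. Nickel carrying the bipyridine ligand inserts into the ring B C4–Br bond to give a divalent arylnickel bromide, capture of the radical gives a trivalent aryl(alkyl)nickel species, and reductive elimination forms the ring B C4–chain C12 bond; the same trivalent species is reached if low-valent nickel captures the radical first and the tethered bromide then adds intramolecularly. The reduced acridine radical returns its electron to nickel, most plausibly at the trivalent arylnickel dihalide stage, so the step is redox-neutral and HBr, held by collidine, is the only stoichiometric by-product. The closest known reaction type is the intermolecular photoredox and nickel ring-opening arylation of 1-arylcycloalkanols with aryl bromides through alkoxy-radical beta-scission; the intramolecular, macrocyclising use is what is new. The 20-membered ring closes by end-to-end C(sp2)–C(sp3) reductive elimination at nickel while the 12-membered carbocycle opens in the same sequence, a net ring expansion by the eight atoms of the diaryl ether unit and not a radical attack on an arene; no stereocentre is formed. The selectivity needed is capture within the same molecule over hydrogen abstraction, arene addition and intermolecular coupling: the unstabilised primary radical has no fast internal hydrogen shift available, slow addition keeps unreacted 8 below the nickel concentration so that its bromide is on nickel before the radical appears, and the 2 mM dilution disfavours dimers.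

Step 5
Reactants: 11 macrocyclic aryl ketone of the tri-O-methyl series
Product: 12 tri-O-methyl macrocycle (20-membered ring, saturated twelve-carbon chain)
Conditions: Et3SiH (4 equiv), TFA/CH2Cl2 (1:1), 0 °C → rt (40 °C if slow)
Reagents that add atoms: none
Why: Ionic hydrogenation: the protonated aryl ketone accepts hydride from the silane, the benzylic alcohol so formed ionises in trifluoroacetic acid, and the cation takes a second hydride to give the methylene group. Aryl methyl ethers, the diaryl ether and the saturated chain are inert to these conditions.

Step 6
Reactants: 12 tri-O-methyl macrocycle
Product: 13 target macrocycle CNP0314249.0 (ring A 1-hydroxy; ring B 2,6-dihydroxy; twelve-carbon chain from ring A C5 to ring B C4)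
Conditions: BBr3 (6 equiv), CH2Cl2, −78 °C → rt; H2O, 0 °C, degassed work-up
Reagents that add atoms: none
Why: Lewis-acid ether cleavage: boron tribromide binds each methoxy oxygen and bromide attacks the methyl carbon in an SN2 step, so only alkyl–oxygen bonds break and the diaryl ether, with two sp2 carbons on oxygen, should survive. Hydrolysis of the aryl borates releases the three phenols; exclusion of air protects the electron-rich triol.

## Compound list

1 | 3,5-dibromoanisole | COc1cc(Br)cc(Br)c1 | starting material
2 | cyclododecanone | O=C1CCCCCCCCCCC1 | starting material
3 | 3-bromo-5-methoxyphenyllithium | [Li]c1cc(Br)cc(OC)c1 | intermediate (not isolated)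
4 | 1-(3-bromo-5-methoxyphenyl)cyclododecan-1-ol | COc1cc(Br)cc(c1)C1(O)CCCCCCCCCCC1 | intermediate
5 | lithium 1-(3-lithio-5-methoxyphenyl)cyclododecan-1-olate | [Li]c1cc(OC)cc(c1)C1(O[Li])CCCCCCCCCCC1 | intermediate (not isolated)
6 | [3-(1-hydroxycyclododecyl)-5-methoxyphenyl]boronic acid | COc1cc(cc(c1)C1(O)CCCCCCCCCCC1)B(O)O | intermediate
7 | 4-bromo-2,6-dimethoxyphenol | COc1cc(Br)cc(OC)c1O | starting material
8 | 1-[3-(4-bromo-2,6-dimethoxyphenoxy)-5-methoxyphenyl]cyclododecan-1-ol | COc1cc(Oc2c(OC)cc(Br)cc2OC)cc(c1)C1(O)CCCCCCCCCCC1 | intermediate
9 | 1-[3-(4-bromo-2,6-dimethoxyphenoxy)-5-methoxyphenyl]cyclododecyloxyl radical | COc1cc(Oc2c(OC)cc(Br)cc2OC)cc(c1)C1([O])CCCCCCCCCCC1 | intermediate (not isolated)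
10 | 12-[3-(4-bromo-2,6-dimethoxyphenoxy)-5-methoxyphenyl]-12-oxododecyl radical | COc1cc(Oc2c(OC)cc(Br)cc2OC)cc(c1)C(=O)CCCCCCCCCC[CH2] | intermediate (not isolated)
11 | macrocyclic aryl ketone, tri-O-methyl series: 20-membered ring in which ring A (1-methoxy, 3-aryloxy, 5-acyl) and ring B (1-aryloxy, 2,6-dimethoxy, 4-alkyl) are joined by the ether oxygen and by an undecamethylene chain ending in the C=O on ring A C5 | COc1cc2cc(c1)Oc1c(OC)cc(cc1OC)CCCCCCCCCCCC2=O | intermediate
12 | tri-O-methyl macrocycle: as 11 with CH2 in place of C=O (dodecamethylene bridge from ring A C5 to ring B C4) | COc1cc2cc(c1)Oc1c(OC)cc(cc1OC)CCCCCCCCCCCC2 | intermediate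
13 | CNP0314249.0: 20-membered diaryl ether macrocycle; ring A 1-hydroxy-3-aryloxy-5-alkyl, ring B 1-aryloxy-2,6-dihydroxy-4-alkyl, dodecamethylene bridge; no stereocentre | Oc1cc2cc(c1)Oc1c(O)cc(cc1O)CCCCCCCCCCCC2 | target

## Step count and risks

Total step count: 6. Longest linear sequence: 6 steps (1 to 13); 2 and 7 each enter in a single step.

**Step 4 (key step, proposed new method).**
- What may go wrong:
  - The primary radical may be quenched by hydrogen abstraction from solvent before nickel captures it.
  - It may couple with an arylnickel on another molecule, giving oligomers.
  - The ring B bromide may be reduced without coupling.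
  - The initial oxidation may be unproductive, because a meta-dioxygenated arene is a poorer redox relay than a para-methoxyphenyl group and back electron transfer may win.
  - Nickel turnover by the weakly reducing acridine radical may also be slow.
- Refinement within the same approach: pre-form the arylnickel bromide of 8 with stoichiometric Ni(cod)2 and the bipyridine ligand before irradiation.
- Fallback with known chemistry, setting out from 1 (with 7 as partner) and rejoining at 12: monolithiation of 1 and trapping with triisopropyl borate gives (3-bromo-5-methoxyphenyl)boronic acid F1. Chan–Lam coupling of F1 with 7 gives 1-bromo-3-(4-bromo-2,6-dimethoxyphenoxy)-5-methoxybenzene F2. Twofold Negishi coupling of F2 with hept-6-enylzinc bromide (Pd(OAc)2, SPhos, THF) gives the bis(hept-6-enyl) diene F3. Ring-closing metathesis of F3 with the second-generation Grubbs catalyst at high dilution gives the 20-membered cycloalkene F4 as a mixture of alkene geometries. Hydrogenation over Pd/C then gives 12, which continues with step 6.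

**Step 2.**
- What may go wrong: incomplete second lithiation, protonation of the aryllithium (loss of bromine without borylation), butylation by the butyl bromide formed in the exchange, and loss of the polar boronic acid on isolation through protodeboronation.
- Fallback from 4, rejoining at 6: palladium-catalysed Miyaura borylation (Pd(dppf)Cl2, bis(pinacolato)diboron, KOAc, dioxane, 90 °C) gives the pinacol boronate 1-[3-methoxy-5-(4,4,5,5-tetramethyl-1,3,2-dioxaborolan-2-yl)phenyl]cyclododecan-1-ol F5. Oxidative cleavage of the pinacol with NaIO4 and NH4OAc in aqueous acetone then gives 6.

**Step 3.**
- What may go wrong: slow aryl transfer and slow C–O bond formation at copper, because the phenol oxygen is flanked by two methoxy groups; the boronic acid is meanwhile consumed by protodeboronation, oxidative hydroxylation and homocoupling.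
- Fallback from 4, rejoining at 8: copper-catalysed halogen exchange (CuI, NaI, trans-N,N'-dimethylcyclohexane-1,2-diamine, dioxane, 110 °C) gives 1-(3-iodo-5-methoxyphenyl)cyclododecan-1-ol F6. Ullmann coupling of F6 with 7 (CuI, picolinic acid, K3PO4, DMSO, 80 °C) then gives 8. This relies on the faster reaction of the aryl iodide and on the deactivation of the bromide that sits para to the phenoxide oxygen.

**Step 5.**
- What may go wrong: the meta oxygen substituents do not stabilise the benzylic cation, so the reduction may stall at the benzylic alcohol or its trifluoroacetate; elimination towards the styrene and alkylation of an electron-rich ring by the cation may also intervene.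
- Fallback from 11, rejoining at 12: condensation with hydrazine hydrate (EtOH, catalytic AcOH, reflux) gives the hydrazone F7. Base-induced loss of nitrogen from F7 (KOtBu, DMSO, rt to 60 °C, Wolff–Kishner reduction in the Cram modification) then gives 12.

## Further compounds

F1 | step 4 | (3-bromo-5-methoxyphenyl)boronic acid | COc1cc(Br)cc(c1)B(O)O
F2 | step 4 | 1-bromo-3-(4-bromo-2,6-dimethoxyphenoxy)-5-methoxybenzene | COc1cc(Br)cc(Oc2c(OC)cc(Br)cc2OC)c1
F3 | step 4 | 1-(hept-6-en-1-yl)-3-[4-(hept-6-en-1-yl)-2,6-dimethoxyphenoxy]-5-methoxybenzene | COc1cc(CCCCCC=C)cc(Oc2c(OC)cc(CCCCCC=C)cc2OC)c1
F4 | step 4 | 20-membered cycloalkene of the tri-O-methyl series, double bond between chain C6 and C7, mixture of alkene geometries | COc1cc2cc(c1)Oc1c(OC)cc(cc1OC)CCCCCC=CCCCCC2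
F5 | step 2 | 1-[3-methoxy-5-(4,4,5,5-tetramethyl-1,3,2-dioxaborolan-2-yl)phenyl]cyclododecan-1-ol | COc1cc(cc(c1)C1(O)CCCCCCCCCCC1)B1OC(C)(C)C(C)(C)O1
F6 | step 3 | 1-(3-iodo-5-methoxyphenyl)cyclododecan-1-ol | COc1cc(I)cc(c1)C1(O)CCCCCCCCCCC1
F7 | step 5 | hydrazone of macrocyclic ketone 11 | COc1cc2cc(c1)Oc1c(OC)cc(cc1OC)CCCCCCCCCCCC2=NN
A1 | alternative 1 | 3-[12-(4-ethynyloxy-3,5-dimethoxyphenyl)dodecyl]cyclobut-2-en-1-one | O=C1C=C(CCCCCCCCCCCCc2cc(OC)c(OC#C)c(OC)c2)C1
A2 | alternative 1 | ring B di-O-methyl ether of the target (ring A phenol free) | Oc1cc2cc(c1)Oc1c(OC)cc(cc1OC)CCCCCCCCCCCC2
A3 | alternative 2 | 1-(8-bromooctyl)-3-[4-(3-bromopropyl)-2,6-dimethoxyphenoxy]-5-methoxybenzene | COc1cc(CCCCCCCCBr)cc(Oc2c(OC)cc(CCCBr)cc2OC)c1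
A4 | alternative 2 | tosylmethyl isocyanide | Cc1ccc(cc1)S(=O)(=O)C[N+]#[C-]
A5 | alternative 2 | macrocyclic alpha-tosyl isocyanide, quaternary at chain C9, racemic | COc1cc2cc(c1)Oc1c(OC)cc(cc1OC)CCCC(S(=O)(=O)c3ccc(C)cc3)([N+]#[C-])CCCCCCCC2
A6 | alternative 3 | 21-membered benzylic sulfone, tri-O-methyl series (SO2 between the ring A benzylic CH2 and an undecamethylene chain to ring B C4) | COc1cc2cc(c1)Oc1c(OC)cc(cc1OC)CCCCCCCCCCCS(=O)(=O)C2
A7 | alternative 3 | macrocyclic styrene, tri-O-methyl series, chain C1=C2, mixture of alkene geometries | COc1cc2cc(c1)Oc1c(OC)cc(cc1OC)CCCCCCCCCCC=C2
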